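Flask zeta cannot use up its electrophile at two nucleophiles per electrophile, since its charge of nucleophile is less than that. Here is the problem, with flask eta beside it.

common to all: electrophile 12 mM; solid base 14.4 mM; time 3.0 h

| flask | nucleophile |
|---|---|
| zeta | 18.0 mM |
| eta | 23.0 mM |

    solid base ⇌ free base, rate k1*(cs1 - [free base]) while solid is left; crystals form when [free base] > cs1 (cs1 = 4.9 mM, k1 = 0.0358 min⁻¹)
    nucleophile + acid set free ⇌ protonated nucleophile, settled at all times (K2 = 1.5 × 10⁵ L mol⁻¹)
    acid set free + free base ⇌ salt of the base, settled at all times (K3 = 93.6 L mol⁻¹)
    electrophile + nucleophile ⇌ acid set free + target (K4 = 4.09, k4 = 3.61 L mol⁻¹ min⁻¹)
    nucleophile + target → over-reaction product (k5 = 1.22 L mol⁻¹ min⁻¹)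

- as a solid, counted per litre of solution: solid base
- at the start none of the solid base is in solution
- run time (zeta): 3.0 h

* part of the electrophile that has reacted at the end, zeta
* part of the electrophile that has reacted at the end, eta
* what raising the concentration of nucleophile from its lowest to its highest value here does to the part of the electrophile that has reacted (changes below 5 percentage points count as none) (it rises / it falls / no change)

Why two? One nucleophile goes into the target, and the acid set free needs a partner. At the start of zeta, bound acid per free acid stands at 2700 on nucleophile, but at 0.459 on free base at its solubility, so I park each acid on a second nucleophile. The half-life of electrophile by the forward rate of its step, at the charged concentrations, is 0.18 h, short against 3.0 h, so I expect nucleophile, the limiting reagent, to stop the flask rather than the clock.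

The clean case of two per electrophile is my zero: zeta reaches 75.0% of its charge. But target takes nucleophile too. Nucleophile stands on the left of both steps, so it cancels from their ratio, the selectivity factor 0.338. Integrating with the back step set aside, over-reaction product holds 18.2% of the charge at that conversion. Each of those costs one more nucleophile, which makes 2.24 per electrophile and brings zeta down to 66.9%.

The weak link is that I counted over-reaction at a conversion zeta does not reach. Reckoned again at the lower conversion, the nucleophile price, nucleophile spent per electrophile reacted, is 2.19, and I commit to 68.4% for zeta. For eta the same two passes start from 95.8% and give 75.8%, then 85.2%. The price grows with conversion, so the closing value lies between them, and I take 80.5%, a rise of 12 percentage points.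

The forecast gives 69.5% (66% to 73%) for zeta and 82.5% (78% to 86%) for eta, and says it rises, calling “nucleophile supply rather than time the limit”. Its numbers stand above mine by 1.1 points and 2 points.

The simulation gives 68.8% for zeta and 82.9% for eta, so it rises, by 14 points. With eta's extra nucleophile taken away, which leaves zeta's charge, the part of the electrophile that has reacted falls from 82.9% to 68.8%, so the nucleophile charge is the main reason for the rise. A neighbour flask, eta with 20 mM of electrophile, should reach 52.4% at zeta's price of 2.19, and it reaches 54.9%.

The constants used here are invented; what happens was integrated by code.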